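The data come from a simulation on assumed constants, and the scatter is random.

**Time first.** Time is what to watch in a repeat of this flask: the share of target in target plus other capture product climbs, and the useful question is when it stops moving.

the same everywhere: substrate 0.050 M
- alder: second nucleophile 0.075 M; solid first nucleophile 0.030 M; run made earlier
- elm: second nucleophile 0.075 M; solid first nucleophile 0.045 M; run made earlier
- flask: second nucleophile 0.0750 M; solid first nucleophile 0.0600 M; time 30 min

| run | time / min | target / % | other capture product / % |
|---|---|---|---|
| alder | 3.00 | 2.2 | 45.5 |
| alder | 6.00 | 7.4 | 65.9 |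
| alder | 10.0 | 9.9 | 74.8 |
| alder | 12.0 | 13.2 | 76.9 |
| alder | 15.0 | 12.9 | 80.0 |
| alder | 20.0 | 15.3 | 78.6 |
| elm | 1.33 | 1.4 | 22.4 |
| elm | 2.50 | 4.2 | 38.8 |
| elm | 4.00 | 4.7 | 55.5 |
| elm | 6.00 | 10.0 | 66.4 |
| elm | 10.0 | 12.1 | 74.0 |
| elm | 20.0 | 14.1 | 78.9 |

(readings scatter by 1 percentage point)

1. share of target in target plus other capture product at 30 s
2. share of target in target plus other capture product at 4.0 min
3. share of target in target plus other capture product at 30 min

- at the start none of the solid first nucleophile is in solution

**Clearing rate.** Take substrate as falling exponentially, with a steady part of it ending as other capture product. Then alder's reading at 6.00 min over its reading at 3.00 min, less one, is the fraction of substrate surviving that interval. This gives the clearing rate, the first-order constant of substrate loss, 0.267 min⁻¹, as a reading, with a half-life of 2.59 min.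

**Late bracket.** Alder and elm, with 0.030 M and 0.045 M of solid, read close together, so this reckoning assumes that the flask follows their curves. Both marks below are readings and carry their scatter. The lower mark is elm's share at 20.0 min, 15.2%. The upper mark is alder's share at 20.0 min with the surviving substrate, 0.476%, all counted as target: 16.7%.

**Early brackets.** At 4.0 min the flask's share should lie between alder's 4.61% at 3.00 min and 10.1% at 6.00 min, and elm reads 7.81% there. At 30 s it should lie above zero and below elm's 5.88% at 1.33 min.

**Forecast and result.** The forecast gives 1.5%, 9% and 17%, the first two inside these brackets and the last above the late one, holding that “the extra solid in flask should change little”. The flask gives 1.90%, 8.55% and 15.8%, each inside its bracket.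

    substrate → intermediate (k = 0.00444 s⁻¹)
    first nucleophile + intermediate → target (k = 2.71 L mol⁻¹ s⁻¹)
    second nucleophile + intermediate → other capture product (k = 0.846 L mol⁻¹ s⁻¹)
    intermediate → decomposed reagent (k = 0.00200 s⁻¹)
    intermediate → side product (k = 0.00151 s⁻¹)
    solid first nucleophile ⇌ first nucleophile, rate k6*(cs6 - [first nucleophile]) while solid is left; crystals form when [first nucleophile] > cs6 (solubility = 17.0 mM, k = 0.00152 s⁻¹)

**Two clocks.** The clearing rate leaves 0.0328% of substrate, the limiting reagent, at 30 min, and the flask holds 0.034%. Dissolving of solid first nucleophile reaches half of its turnover up to then at 8.85 min, later than the substrate half-life. The step to other capture product has 99% of its turnover up to 30 min behind it at 15.0 min, and from then to 30.0 min first nucleophile goes from 0.00948 M to 0.0149 M and target from 13.8% to 14.8%.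

**Second flask.** In a neighbour flask with 0.045 M of second nucleophile, the same clearing rate again leaves 0.0328% of substrate at 30 min. The computed neighbour flask holds 0.034%, with a share of 24.5%.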